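## Retrosynthetic overview

- Target 18 ← global hydrogenolysis of the perbenzylated digallate 17 ← double esterification of diol 15 (3-OH and 5-OH free, O7 and the B ring benzylated) ← 3-ol 14 ← 3-boronate 13.
- Key disconnection of the pyran (C) ring of 13 at C2–C3 and O1–C8a: an A-ring aryl bromide carrying a CH2–CH(Bpin)2 arm (10) plus the B-ring aldehyde 11. A Cu-catalysed enantio- and syn-selective 1,2-addition is followed in the same flask by a Pd-catalysed O-arylation.
- Enabling feature: C2 of the pyran ring is a benzylic carbon bearing O1 and the pyrogallol B ring (a latent ArCHO). Its neighbour C3 carries an oxygen cis to that ring, which can be held as a C–B bond and oxidised with retention. O1 sits on aromatic C8a of the phloroglucinol A ring (a latent aryl bromide).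
- 10 ← benzylic bromide 7 + CH2(Bpin)2; 7 ← 1,3-bis(benzyloxy)-5-bromobenzene by formylation, chelation-controlled mono-debenzylation (this differentiates O5 from O7), MOM protection, reduction and bromination.
- Ring order: the A and B rings are bought as arenes; the C ring is the only ring made, in step 7.

Key step: step 7

Remark: compounds 1, 8, 11 and 16 are taken as commercial, and the phosphoramidite enantiomer in step 7 is taken to be the one that delivers the (1S,2R) adduct.

## Route

Step 1
Reactants: 1 1,3-bis(benzyloxy)-5-bromobenzene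
Product: 3 2,4-bis(benzyloxy)-6-bromobenzaldehyde, via aryl iminium chloride 2 (not isolated)
Conditions: (chloromethylene)dimethyliminium chloride, DMF, 0 to 80 °C; then H2O
Reagents that add atoms: (chloromethylene)dimethyliminium chloride, C[N+](C)=CCl.[Cl-]; water, O
Why: Vilsmeier–Haack formylation, in which the chloroiminium ion should attack the position para to one benzyloxy group and ortho to the other (next to bromine), as is usual for 3,5-dialkoxyhalobenzenes, and the iminium salt 2 is hydrolysed on work-up.

Step 2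
Reactants: 3 2,4-bis(benzyloxy)-6-bromobenzaldehyde
Product: 4 4-(benzyloxy)-2-bromo-6-hydroxybenzaldehyde
Conditions: MgBr2·OEt2, toluene/Et2O, 80 °C; then 1 M HCl
Reagents that add atoms: none
Why: Chelation-controlled ether cleavage, in which Mg2+ bridges the formyl oxygen and the ortho benzyloxy oxygen so that bromide removes only that benzyl group and the para benzyl ether (future O7) stays.

Step 3
Reactants: 4 4-(benzyloxy)-2-bromo-6-hydroxybenzaldehyde
Product: 5 4-(benzyloxy)-2-bromo-6-(methoxymethoxy)benzaldehyde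
Conditions: MOMCl, iPr2NEt, CH2Cl2, 0 °C to rt
Reagents that add atoms: chloromethyl methyl ether, COCCl
Why: O-alkylation of the phenol (acetal formation) should place a base-stable, acid-labile tag on the oxygen that becomes O5.

Step 4
Reactants: 5 4-(benzyloxy)-2-bromo-6-(methoxymethoxy)benzaldehyde
Product: 6 [4-(benzyloxy)-2-bromo-6-(methoxymethoxy)phenyl]methanol
Conditions: NaBH4, MeOH/THF, 0 °C
Reagents that add atoms: none
Why: Borohydride reduction of the aldehyde, which leaves the aryl bromide, the acetal and the benzyl ether untouched.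

Step 5
Reactants: 6 [4-(benzyloxy)-2-bromo-6-(methoxymethoxy)phenyl]methanol
Product: 7 5-(benzyloxy)-1-bromo-2-(bromomethyl)-3-(methoxymethoxy)benzene
Conditions: CBr4, PPh3, CH2Cl2, 0 °C; used at once
Reagents that add atoms: carbon tetrabromide, BrC(Br)(Br)Br
Why: Appel reaction, whose neutral conditions should keep the MOM acetal while the activated benzylic alcohol is converted into the bromide.

Step 6
Reactants: 7 5-(benzyloxy)-1-bromo-2-(bromomethyl)-3-(methoxymethoxy)benzene; 8 2,2'-methylenebis(4,4,5,5-tetramethyl-1,3,2-dioxaborolane) [CH2(Bpin)2]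
Product: 10 2,2'-{2-[4-(benzyloxy)-2-bromo-6-(methoxymethoxy)phenyl]ethane-1,1-diyl}bis(4,4,5,5-tetramethyl-1,3,2-dioxaborolane), via lithiated diborylmethane 9 (not isolated)
Conditions: LiTMP (1.0 equiv to 8), THF, 0 °C; then 7, 0 °C to rt
Reagents that add atoms: none
Why: Deprotonation of CH2(Bpin)2 gives the doubly boron-stabilised carbanion 9, which should displace the benzylic bromide by SN2, the standard alkylation route to 1,1-diborylalkanes.

Step 7
Reactants: 10 2,2'-{2-[4-(benzyloxy)-2-bromo-6-(methoxymethoxy)phenyl]ethane-1,1-diyl}bis(4,4,5,5-tetramethyl-1,3,2-dioxaborolane); 11 3,4,5-tris(benzyloxy)benzaldehyde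
Product: 13 2-{(2S,3R)-7-(benzyloxy)-5-(methoxymethoxy)-2-[3,4,5-tris(benzyloxy)phenyl]-3,4-dihydro-2H-chromen-3-yl}-4,4,5,5-tetramethyl-1,3,2-dioxaborolane (2,3-cis), via lithium syn-β-boryl alkoxide 12 (not isolated)
Conditions: Cu(MeCN)4PF6 (10 mol%), chiral BINOL-phosphoramidite L* (12 mol%), LiOtBu (1.2 equiv), THF, rt; then RockPhos Pd G3 (5 mol%), toluene, 50 °C
Reagents that add atoms: none
Why: Proposed new method: LiOtBu activates one of the two enantiotopic Bpin groups of 10 and the phosphoramidite–Cu(I) complex takes over the alkyl group as a configurationally defined α-boryl alkylcopper, which adds to the C=O of 11 through a closed four-centred transition state to give the syn β-boryl alkoxide 12 (bond C2–C3); Pd(0) then inserts into the C8a–Br bond, the alkoxide displaces bromide on palladium and C(aryl)–O reductive elimination forms bond O1–C8a. The closest known reaction types are the Cu/phosphoramidite-catalysed enantio- and syn-selective 1,2-addition of 1,1-diborylalkanes to aryl aldehydes and the Pd-catalysed intramolecular O-arylation of secondary alcohols with aryl bromides (Buchwald–Hartwig-type etherification); what is new is their relay in one flask on a β-boryl alkoxide. The only ring closed is the six-membered pyran ring, by reductive elimination from a seven-membered oxapalladacycle (formally a 6-exo attack of O1 on C8a). Both stereocentres are set by the chiral ligand on copper: C3 by the choice between the enantiotopic boryl groups and stereoretentive C–C bond formation, C2 by the aldehyde face taken in the closed transition state, which places B and O syn (the later 2,3-cis relationship); the ring closure touches neither. The step needs chemoselectivity between the two future oxygens and between the two metals: O3 is still a C–B bond so only O1 can be arylated (no dihydrobenzofuran), the aryl bromide is inert to Cu(I) at room temperature, and the secondary alkyl–Bpin is inert to Pd under these conditions.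

Step 8
Reactants: 13 2-{(2S,3R)-7-(benzyloxy)-5-(methoxymethoxy)-2-[3,4,5-tris(benzyloxy)phenyl]-3,4-dihydro-2H-chromen-3-yl}-4,4,5,5-tetramethyl-1,3,2-dioxaborolane
Product: 14 (2R,3R)-7-(benzyloxy)-5-(methoxymethoxy)-2-[3,4,5-tris(benzyloxy)phenyl]-3,4-dihydro-2H-chromen-3-ol
Conditions: 30% H2O2, 3 M NaOH, THF, 0 °C to rt
Reagents that add atoms: hydrogen peroxide, OO
Why: Oxidation of the C–B bond by 1,2-migration in the hydroperoxide ate complex proceeds with retention, so C3–B should become C3–OH with the cis relationship intact, as in the hydroboration–oxidation of flav-3-enes.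

Step 9
Reactants: 14 (2R,3R)-7-(benzyloxy)-5-(methoxymethoxy)-2-[3,4,5-tris(benzyloxy)phenyl]-3,4-dihydro-2H-chromen-3-ol
Product: 15 (2R,3R)-7-(benzyloxy)-2-[3,4,5-tris(benzyloxy)phenyl]-3,4-dihydro-2H-chromene-3,5-diol
Conditions: HCl (cat.), MeOH/THF, 45 °C
Reagents that add atoms: none
Why: Acid-catalysed acetal exchange with methanol should cleave the aryl MOM ether and free the 5-OH, while the benzyl ethers and both stereocentres are left alone.

Step 10
Reactants: 15 (2R,3R)-7-(benzyloxy)-2-[3,4,5-tris(benzyloxy)phenyl]-3,4-dihydro-2H-chromene-3,5-diol; 16 3,4,5-tris(benzyloxy)benzoic acid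
Product: 17 (2R,3R)-7-(benzyloxy)-2-[3,4,5-tris(benzyloxy)phenyl]-3,4-dihydro-2H-chromene-3,5-diyl bis[3,4,5-tris(benzyloxy)benzoate]
Conditions: 16 (2.4 equiv), DCC (2.6 equiv), DMAP (0.5 equiv), CH2Cl2, rt
Reagents that add atoms: none
Why: Steglich esterification with excess acid should acylate both the phenolic 5-OH and the secondary 3-OH in one operation without touching a stereocentre.

Step 11
Reactants: 17 (2R,3R)-7-(benzyloxy)-2-[3,4,5-tris(benzyloxy)phenyl]-3,4-dihydro-2H-chromene-3,5-diyl bis[3,4,5-tris(benzyloxy)benzoate]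
Product: 18 epigallocatechin 3,5-digallate [(2R,3R)-7-hydroxy-2-(3,4,5-trihydroxyphenyl)-3,4-dihydro-2H-chromene-3,5-diyl bis(3,4,5-trihydroxybenzoate)]
Conditions: H2 (1 atm), 20% Pd(OH)2/C, THF/EtOAc, rt
Reagents that add atoms: none
Why: Catalytic hydrogenolysis should remove all ten primary benzyl ethers, while the two gallate esters and the hindered secondary C2–O1 bond of the pyran ring are cleaved far more slowly.

## Compound list

1 | 1,3-bis(benzyloxy)-5-bromobenzene | Brc1cc(OCc2ccccc2)cc(OCc2ccccc2)c1 | starting material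
2 | N-{[2,4-bis(benzyloxy)-6-bromophenyl]methylidene}-N-methylmethanaminium chloride | C[N+](C)=Cc1c(Br)cc(OCc2ccccc2)cc1OCc1ccccc1.[Cl-] | intermediate (not isolated)
3 | 2,4-bis(benzyloxy)-6-bromobenzaldehyde | O=Cc1c(Br)cc(OCc2ccccc2)cc1OCc1ccccc1 | intermediate
4 | 4-(benzyloxy)-2-bromo-6-hydroxybenzaldehyde | O=Cc1c(Br)cc(OCc2ccccc2)cc1O | intermediate
5 | 4-(benzyloxy)-2-bromo-6-(methoxymethoxy)benzaldehyde | COCOc1cc(OCc2ccccc2)cc(Br)c1C=O | intermediate
6 | [4-(benzyloxy)-2-bromo-6-(methoxymethoxy)phenyl]methanol | COCOc1cc(OCc2ccccc2)cc(Br)c1CO | intermediate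
7 | 5-(benzyloxy)-1-bromo-2-(bromomethyl)-3-(methoxymethoxy)benzene | COCOc1cc(OCc2ccccc2)cc(Br)c1CBr | intermediate
8 | 2,2'-methylenebis(4,4,5,5-tetramethyl-1,3,2-dioxaborolane) | CC1(C)OB(CB2OC(C)(C)C(C)(C)O2)OC1(C)C | starting material
9 | [bis(4,4,5,5-tetramethyl-1,3,2-dioxaborolan-2-yl)methyl]lithium | [Li]C(B1OC(C)(C)C(C)(C)O1)B1OC(C)(C)C(C)(C)O1 | intermediate (not isolated)
10 | 2,2'-{2-[4-(benzyloxy)-2-bromo-6-(methoxymethoxy)phenyl]ethane-1,1-diyl}bis(4,4,5,5-tetramethyl-1,3,2-dioxaborolane) | COCOc1cc(OCc2ccccc2)cc(Br)c1CC(B1OC(C)(C)C(C)(C)O1)B1OC(C)(C)C(C)(C)O1 | intermediate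
11 | 3,4,5-tris(benzyloxy)benzaldehyde | O=Cc1cc(OCc2ccccc2)c(OCc2ccccc2)c(OCc2ccccc2)c1 | starting material
12 | lithium (1S,2R)-3-[4-(benzyloxy)-2-bromo-6-(methoxymethoxy)phenyl]-2-(4,4,5,5-tetramethyl-1,3,2-dioxaborolan-2-yl)-1-[3,4,5-tris(benzyloxy)phenyl]propan-1-olate (syn) | COCOc1cc(OCc2ccccc2)cc(Br)c1C[C@@H](B1OC(C)(C)C(C)(C)O1)[C@@H](c1cc(OCc2ccccc2)c(OCc2ccccc2)c(OCc2ccccc2)c1)[O-].[Li+] | intermediate (not isolated)
13 | 2-{(2S,3R)-7-(benzyloxy)-5-(methoxymethoxy)-2-[3,4,5-tris(benzyloxy)phenyl]-3,4-dihydro-2H-chromen-3-yl}-4,4,5,5-tetramethyl-1,3,2-dioxaborolane (2,3-cis) | COCOc1cc(OCc2ccccc2)cc2c1C[C@@H](B1OC(C)(C)C(C)(C)O1)[C@@H](c1cc(OCc3ccccc3)c(OCc3ccccc3)c(OCc3ccccc3)c1)O2 | intermediate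
14 | (2R,3R)-7-(benzyloxy)-5-(methoxymethoxy)-2-[3,4,5-tris(benzyloxy)phenyl]-3,4-dihydro-2H-chromen-3-ol | COCOc1cc(OCc2ccccc2)cc2c1C[C@@H](O)[C@@H](c1cc(OCc3ccccc3)c(OCc3ccccc3)c(OCc3ccccc3)c1)O2 | intermediate
15 | (2R,3R)-7-(benzyloxy)-2-[3,4,5-tris(benzyloxy)phenyl]-3,4-dihydro-2H-chromene-3,5-diol | Oc1cc(OCc2ccccc2)cc2c1C[C@@H](O)[C@@H](c1cc(OCc3ccccc3)c(OCc3ccccc3)c(OCc3ccccc3)c1)O2 | intermediate
16 | 3,4,5-tris(benzyloxy)benzoic acid | OC(=O)c1cc(OCc2ccccc2)c(OCc2ccccc2)c(OCc2ccccc2)c1 | starting material
17 | (2R,3R)-7-(benzyloxy)-2-[3,4,5-tris(benzyloxy)phenyl]-3,4-dihydro-2H-chromene-3,5-diyl bis[3,4,5-tris(benzyloxy)benzoate] | O=C(Oc1cc(OCc2ccccc2)cc2c1C[C@@H](OC(=O)c1cc(OCc3ccccc3)c(OCc3ccccc3)c(OCc3ccccc3)c1)[C@@H](c1cc(OCc3ccccc3)c(OCc3ccccc3)c(OCc3ccccc3)c1)O2)c1cc(OCc2ccccc2)c(OCc2ccccc2)c(OCc2ccccc2)c1 | intermediate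
18 | epigallocatechin 3,5-digallate, (2R,3R) | O=C(Oc1cc(O)cc2c1C[C@@H](OC(=O)c1cc(O)c(O)c(O)c1)[C@@H](c1cc(O)c(O)c(O)c1)O2)c1cc(O)c(O)c(O)c1 | target

## Step count and risks

Total steps: 11. Longest linear sequence: 11 steps (1 to 18); compounds 8, 11 and 16 enter as purchased materials.

**Step 7 (proposed new method).** The β-boryl alkoxide 12 may lose boron and oxygen by syn elimination (boron–Wittig-type olefination) before the C–O bond forms. The palladium alkoxide may undergo β-hydride elimination to the ketone, and the copper catalyst and phosphoramidite may slow the palladium cycle. The fallback uses known chemistry and separates the two bond formations so that no stoichiometric alkoxide is present during ring closure. It sets out from 10 and 11: only the Cu/phosphoramidite-catalysed 1,2-addition is run and quenched cold with aqueous NH4Cl. This gives the neutral syn β-hydroxy boronate (1S,2R)-3-[4-(benzyloxy)-2-bromo-6-(methoxymethoxy)phenyl]-2-(4,4,5,5-tetramethyl-1,3,2-dioxaborolan-2-yl)-1-[3,4,5-tris(benzyloxy)phenyl]propan-1-ol F1. F1 is then cyclised in a separate Pd-catalysed intramolecular O-arylation under weak base (Pd(OAc)2, a di-tert-butylbiarylphosphine, Cs2CO3, toluene, 60–70 °C). The fallback returns to the route at 13.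

**Step 6.** The ortho/para-alkoxy benzylic bromide 7 ionises easily, so Friedel–Crafts self-condensation or hydrolysis may outrun the alkylation, and the product may be alkylated a second time. The fallback avoids a benzylic electrophile altogether and sets out from aldehyde 5. Ohira–Bestmann homologation (dimethyl (1-diazo-2-oxopropyl)phosphonate, K2CO3, MeOH) should give the terminal alkyne 5-(benzyloxy)-1-bromo-2-ethynyl-3-(methoxymethoxy)benzene F2. A sequential double anti-Markovnikov hydroboration with pinacolborane under Rh(I)/bisphosphine catalysis places both boron atoms on the terminal carbon. The fallback returns to the route at 10 and makes steps 4 and 5 unnecessary.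

**Step 11.** Hydrogenolysis of ten benzyl ethers may stall as partly deprotected polyphenols adsorb on the catalyst, and the phenolic 5-O-gallate may be solvolysed during a long reaction. The fallback replaces the reductive cleavage by a Lewis-acid dealkylation. It sets out from 17, which is treated with BCl3 and pentamethylbenzene (cation scavenger) in CH2Cl2 at −78 °C; such conditions are known to leave aryl esters intact. It returns directly at 18 and makes no new compound.

## Further compounds

F1 | step 7 | (1S,2R)-3-[4-(benzyloxy)-2-bromo-6-(methoxymethoxy)phenyl]-2-(4,4,5,5-tetramethyl-1,3,2-dioxaborolan-2-yl)-1-[3,4,5-tris(benzyloxy)phenyl]propan-1-ol | COCOc1cc(OCc2ccccc2)cc(Br)c1C[C@@H](B1OC(C)(C)C(C)(C)O1)[C@@H](c1cc(OCc2ccccc2)c(OCc2ccccc2)c(OCc2ccccc2)c1)O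
F2 | step 6 | 5-(benzyloxy)-1-bromo-2-ethynyl-3-(methoxymethoxy)benzene | COCOc1cc(OCc2ccccc2)cc(Br)c1C#C
F0 | step 11 | none | none
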